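The route builds ring A and the pyran ring last, from an open chain in which C3 is already fixed. In ring A the C7 hydroxyl sits meta to both the C5 methoxyl and the ring oxygen on C8a, and C4a bears carbon. That is the arrangement produced when a vinylketene is joined to an alkynyl ether. Photolysis of an (R)-α-diazo ketone carrying a 1-methoxyvinyl ketone and a tethered ethynyl ether should form C7–C8, C4a–C8a and C6–C7 in one operation, closing both rings with the three ring-A oxygens already differentiated. The precursor comes from auxiliary-controlled allylation of the B-ring arylacetic acid.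

Key step: step 14

Remark: "Ar" stands for 4-methoxy-2-(methoxymethoxy)-3-(3-methylbut-2-en-1-yl)phenyl, and chroman numbering (O1, C2–C4, C4a, C5–C8, C8a) is also used for open-chain intermediates. C3 is R in the target, and because the ranking CH2–O (or C=O) > Ar > CH2 holds in every intermediate, the centre is R from 16 onward.

Assumption: the ynol ether and 2-methoxy enone intermediates (30, 33) are purified on triethylamine-deactivated silica and kept cold and dark.

Step 1
Reactants: 1 3-methoxyphenol
Product: 2 1-methoxy-3-(methoxymethoxy)benzene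
Conditions: MOMCl, i-Pr2NEt, CH2Cl2, 0 °C → rt
Reagents that add atoms: chloromethyl methyl ether, COCCl
Why: O-alkylation of the phenol with an α-chloro ether (MOM protection) gives an acetal that withstands the later bases and hydrides and directs both metalations.

Step 2
Reactants: 2 1-methoxy-3-(methoxymethoxy)benzene; 3 prenyl bromide
Product: 5 1-methoxy-3-(methoxymethoxy)-2-(3-methylbut-2-en-1-yl)benzene, via aryllithium 4 (not isolated)
Conditions: n-BuLi, THF, 0 °C → rt; CuI (10 mol %), 3, −78 °C → rt
Reagents that add atoms: none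
Why: Directed ortho-metalation removes the ring hydrogen flanked by OMOM and OMe, and copper-catalysed allylic substitution at the primary carbon of prenyl bromide gives the linear prenyl arene.

Step 3
Reactants: 5 1-methoxy-3-(methoxymethoxy)-2-(3-methylbut-2-en-1-yl)benzene; 6 ethylene oxide
Product: 8 2-Ar-ethan-1-ol, via aryllithium 7 (not isolated)
Conditions: n-BuLi, TMEDA, THF, −20 → 0 °C; 6 (THF solution), −78 °C → rt; aq NH4Cl
Reagents that add atoms: none
Why: A second directed ortho-metalation occurs at the only free position next to OMOM, the stronger director, and the aryllithium opens the epoxide to the 2-arylethanol.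

Step 4
Reactants: 8 2-Ar-ethan-1-ol
Product: 10 2-Ar-acetic acid, via aldehyde 9 (not isolated)
Conditions: TEMPO (20 mol %), PhI(OAc)2 (2.2 equiv), MeCN/H2O 1:1, rt
Reagents that add atoms: water, O
Why: TEMPO/PhI(OAc)2 oxidation (oxoammonium catalysis) takes the primary alcohol through aldehyde 9, whose hydrate is oxidised on to the acid under conditions that spare the MOM acetal, the prenyl alkene and the electron-rich ring.

Step 5
Reactants: 10 2-Ar-acetic acid; 11 (4R)-4-benzyl-1,3-oxazolidin-2-one
Product: 13 (4R)-4-benzyl-3-(2-Ar-acetyl)-1,3-oxazolidin-2-one, via mixed anhydride 12 (not isolated)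
Conditions: PivCl, Et3N, THF, −20 °C; then 11, LiCl, −20 °C → rt
Reagents that add atoms: none
Why: N-acylation of the oxazolidinone through the mixed pivalic anhydride with LiCl/Et3N activation loads the arylacetic acid onto the auxiliary without strong base.

Step 6
Reactants: 13 (4R)-4-benzyl-3-(2-Ar-acetyl)-1,3-oxazolidin-2-one; 14 allyl bromide
Product: 16 (4R)-4-benzyl-3-[(2R)-2-Ar-pent-4-enoyl]-1,3-oxazolidin-2-one, via sodium enolate 15 (not isolated)
Conditions: NaHMDS (1.05 equiv), THF, −78 °C; 14 (3 equiv), −78 → −45 °C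
Reagents that add atoms: none
Why: Evans asymmetric alkylation, in which the chelated (Z)-sodium enolate is attacked by allyl bromide on the face opposite the C4 benzyl group of the (R)-auxiliary, should set the new centre (future C3) as R, with the minor diastereomer removable by chromatography.

Step 7
Reactants: 16 (4R)-4-benzyl-3-[(2R)-2-Ar-pent-4-enoyl]-1,3-oxazolidin-2-one
Product: 17 (2R)-2-Ar-pent-4-en-1-ol
Conditions: LiBH4, MeOH (1.5 equiv), THF, 0 °C
Reagents that add atoms: none
Why: Borohydride reduction at the exocyclic imide carbonyl (reductive auxiliary cleavage) gives the primary alcohol without enolisation, so the α-aryl stereocentre is retained and the auxiliary is released for reuse.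

Step 8
Reactants: 17 (2R)-2-Ar-pent-4-en-1-ol; 18 trichloroethylene
Product: 20 1-[(2R)-1-{[(E)-1,2-dichloroethenyl]oxy}pent-4-en-2-yl]-4-methoxy-2-(methoxymethoxy)-3-(3-methylbut-2-en-1-yl)benzene, via potassium alkoxide 19 (not isolated)
Conditions: KH (2.2 equiv), THF, 0 °C → rt; 18, −50 °C → rt
Reagents that add atoms: none
Why: O-dichlorovinylation, in which the alkoxide adds anti to dichloroacetylene generated in the flask from trichloroethylene, gives the (E)-1,2-dichlorovinyl ether, a masked ynol ether that tolerates borane, oxidant and amide coupling.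

Step 9
Reactants: 20 (E)-1,2-dichlorovinyl ether of 17
Product: 22 (4R)-5-{[(E)-1,2-dichloroethenyl]oxy}-4-Ar-pentan-1-ol, via alkylborane 21 (not isolated)
Conditions: 9-BBN, THF, 0 °C → rt; then 3 M NaOH, 30% H2O2, 0 °C
Reagents that add atoms: hydrogen peroxide, OO
Why: Anti-Markovnikov hydroboration–oxidation with 9-BBN strongly prefers the monosubstituted alkene over the trisubstituted prenyl alkene and the chlorine-deactivated enol ether, and alkaline peroxide turns C–B into C–OH.

Step 10
Reactants: 22 (4R)-5-{[(E)-1,2-dichloroethenyl]oxy}-4-Ar-pentan-1-ol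
Product: 24 (4R)-5-{[(E)-1,2-dichloroethenyl]oxy}-4-Ar-pentanoic acid, via aldehyde 23 (not isolated)
Conditions: TEMPO (20 mol %), PhI(OAc)2 (2.2 equiv), MeCN/H2O 1:1, rt
Reagents that add atoms: water, O
Why: The same TEMPO/PhI(OAc)2 oxidation carries the primary alcohol through aldehyde 23 to the acid and leaves the dichlorovinyl ether, MOM acetal and prenyl group untouched.

Step 11
Reactants: 24 (4R)-5-{[(E)-1,2-dichloroethenyl]oxy}-4-Ar-pentanoic acid
Product: 26 (4R)-5-{[(E)-1,2-dichloroethenyl]oxy}-N-methoxy-N-methyl-4-Ar-pentanamide, via acylimidazole 25 (not isolated)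
Conditions: CDI, CH2Cl2, rt; then MeNH(OMe)·HCl, rt
Reagents that add atoms: N,O-dimethylhydroxylamine hydrochloride, CNOC.Cl
Why: Amide coupling through the acylimidazole (CDI activation) gives the Weinreb amide under near-neutral conditions.

Step 12
Reactants: 26 Weinreb amide; 27 methyl vinyl ether
Product: 30 (6R)-7-(ethynyloxy)-2-methoxy-6-Ar-hept-1-en-3-one, via tetrahedral adduct 28 (not isolated), via lithium alkynyl ether 29 (not isolated)
Conditions: 27, t-BuLi, THF, −78 → 0 °C (gives 1-methoxyvinyllithium, 3 equiv); 26, −78 °C; then n-BuLi (3 equiv), −78 → −40 °C; MeOH, −78 °C; pH 7 buffer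
Reagents that add atoms: none
Why: Weinreb ketone synthesis followed in the same flask by dehydrochlorination and chlorine–lithium exchange of the dichlorovinyl ether should work because the chelated adduct 28 is inert to further organolithium at −78 °C and so masks C7 while n-BuLi unveils the alkyne, and protonation then releases the terminal ynol ether and the 2-methoxy enone together.

Step 13
Reactants: 30 (6R)-7-(ethynyloxy)-2-methoxy-6-Ar-hept-1-en-3-one
Product: 33 (6R)-4-diazo-7-(ethynyloxy)-2-methoxy-6-Ar-hept-1-en-3-one, via lithium enolate 31 (not isolated), via trifluoroacetyl diketone 32 (not isolated)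
Conditions: LiHMDS (1.1 equiv), THF, −78 °C; CF3CO2CH2CF3, −78 °C; cold aq NaH2PO4 wash; then MsN3 (1.3 equiv), Et3N, H2O (1 equiv), MeCN, 0 °C → rt
Reagents that add atoms: methanesulfonyl azide, CS(=O)(=O)N=[N+]=[N-]
Why: Detrifluoroacetylative diazo transfer (kinetic enolisation at the only enolisable carbon, the future C4a, then C-trifluoroacetylation and N2 transfer from mesyl azide with loss of the activating group) is the standard entry to α′-diazo enones, and its base-only conditions with a buffered work-up spare the ynol ether and cannot touch C3.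

Step 14
Reactants: 33 (6R)-4-diazo-7-(ethynyloxy)-2-methoxy-6-Ar-hept-1-en-3-one
Product: 38 (3R)-5-methoxy-3-Ar-3,4-dihydro-2H-1-benzopyran-7-ol, via vinylketene 34 (not isolated), via vinylcyclobutenone 35 (not isolated), via dienylketene 36 (not isolated), via cyclohexadienone 37 (not isolated)
Conditions: hν (350–365 nm, Pyrex), degassed ClCH2CH2Cl (0.005 M), 15 °C until 33 is consumed; then 80 °C, dark
Reagents that add atoms: none
Why: Proposed new method: light expels N2 and the 1-methoxyvinyl group migrates to the carbene carbon (photochemical Wolff rearrangement), giving vinylketene 34; its carbonyl carbon (future C7) is attacked by the unsubstituted, nucleophilic alkyne carbon (C8) and the oxygen-bearing alkyne carbon (C8a) bonds to the ketene α-carbon (C4a), so that a [2+2] cycloaddition gives fused 4-vinylcyclobutenone 35, which opens by 4π-electrocyclic cleavage of C7–C4a to dienylketene 36, closes by 6π-electrocyclisation (C6–C7) to dienone 37 and tautomerises to the phenol. The closest known reaction type is the photochemical Danheiser benzannulation of α′-diazo enones with alkoxy- or siloxyalkynes, which is intermolecular, together with its tethered ynamide variants; a tethered ynol ether has no precedent. The pyran ring closes in the cycloaddition through the C4a–C8a bond, a 6-exo-dig closure onto the alkyne across a three-carbon tether, and ring A closes by the thermally allowed disrotatory 6π-electrocyclisation of 36 followed by enolisation. No stereocentre is created: the quaternary C4a centre of 35 is lost again on ring opening, and C3, set in step 6, sees neither acid nor base. The step needs head-to-tail regiochemistry in the cycloaddition, secured by the polarisation of the ynol ether and by the tether (the reverse mode would need a seven-membered ring), inward rotation of the vinyl group during ring opening, enforced because C4a=C8a must become a cis alkene inside the pyran, and preference for the ynol ether over the prenyl alkene and over a 1,2-hydrogen shift in the carbene, served by the electron-rich alkyne, high dilution and irradiation near 15 °C, which also keeps the ynol ether below its retro-ene temperature until it is consumed.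

Step 15
Reactants: 38 (3R)-5-methoxy-3-Ar-3,4-dihydro-2H-1-benzopyran-7-ol
Product: 39 (3R)-3-[2-hydroxy-4-methoxy-3-(3-methylbut-2-en-1-yl)phenyl]-5-methoxy-3,4-dihydro-2H-1-benzopyran-7-ol
Conditions: HCl (ca. 1 M) in MeOH, rt
Reagents that add atoms: none
Why: Acid-catalysed acetal cleavage (transacetalisation to dimethoxymethane) frees the 2′-phenol, and dilute methanolic HCl at ambient temperature is milder than the conditions under which an ortho-prenyl phenol cyclises to a dimethylchroman, while C3 has no epimerisable hydrogen.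

Compound list

1 | 3-methoxyphenol | COc1cccc(O)c1 | starting material
2 | 1-methoxy-3-(methoxymethoxy)benzene | COCOc1cccc(OC)c1 | intermediate
3 | prenyl bromide (1-bromo-3-methylbut-2-ene) | CC(C)=CCBr | starting material
4 | [2-methoxy-6-(methoxymethoxy)phenyl]lithium | [Li]c1c(OC)cccc1OCOC | intermediate
5 | 1-methoxy-3-(methoxymethoxy)-2-(3-methylbut-2-en-1-yl)benzene | COCOc1cccc(OC)c1CC=C(C)C | intermediate
6 | ethylene oxide (oxirane) | C1CO1 | starting material
7 | [4-methoxy-2-(methoxymethoxy)-3-(3-methylbut-2-en-1-yl)phenyl]lithium | [Li]c1ccc(OC)c(CC=C(C)C)c1OCOC | intermediate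
8 | 2-[4-methoxy-2-(methoxymethoxy)-3-(3-methylbut-2-en-1-yl)phenyl]ethan-1-ol | OCCc1ccc(OC)c(CC=C(C)C)c1OCOC | intermediate
9 | 2-[4-methoxy-2-(methoxymethoxy)-3-(3-methylbut-2-en-1-yl)phenyl]acetaldehyde | O=CCc1ccc(OC)c(CC=C(C)C)c1OCOC | intermediate
10 | 2-[4-methoxy-2-(methoxymethoxy)-3-(3-methylbut-2-en-1-yl)phenyl]acetic acid | OC(=O)Cc1ccc(OC)c(CC=C(C)C)c1OCOC | intermediate
11 | (4R)-4-benzyl-1,3-oxazolidin-2-one | O=C1N[C@H](Cc2ccccc2)CO1 | starting material
12 | mixed anhydride of 10 with pivalic acid | CC(C)(C)C(=O)OC(=O)Cc1ccc(OC)c(CC=C(C)C)c1OCOC | intermediate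
13 | (4R)-4-benzyl-3-(2-Ar-acetyl)-1,3-oxazolidin-2-one | O=C(Cc1ccc(OC)c(CC=C(C)C)c1OCOC)N1[C@H](Cc2ccccc2)COC1=O | intermediate
14 | allyl bromide (3-bromoprop-1-ene) | C=CCBr | starting material
15 | sodium (Z)-enolate of 13 | [Na+].[O-]/C(=C\c1ccc(OC)c(CC=C(C)C)c1OCOC)N1[C@H](Cc2ccccc2)COC1=O | intermediate
16 | (4R)-4-benzyl-3-[(2R)-2-Ar-pent-4-enoyl]-1,3-oxazolidin-2-one | C=CC[C@H](c1ccc(OC)c(CC=C(C)C)c1OCOC)C(=O)N1[C@H](Cc2ccccc2)COC1=O | intermediate
17 | (2R)-2-Ar-pent-4-en-1-ol | C=CC[C@H](c1ccc(OC)c(CC=C(C)C)c1OCOC)CO | intermediate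
18 | trichloroethylene | ClC=C(Cl)Cl | starting material
19 | potassium (2R)-2-Ar-pent-4-en-1-olate | C=CC[C@H](c1ccc(OC)c(CC=C(C)C)c1OCOC)C[O-].[K+] | intermediate
20 | 1-[(2R)-1-{[(E)-1,2-dichloroethenyl]oxy}pent-4-en-2-yl]-4-methoxy-2-(methoxymethoxy)-3-(3-methylbut-2-en-1-yl)benzene | C=CC[C@H](c1ccc(OC)c(CC=C(C)C)c1OCOC)CO/C(Cl)=C\Cl | intermediate
21 | 9-[(4R)-5-{[(E)-1,2-dichloroethenyl]oxy}-4-Ar-pentyl]-9-borabicyclo[3.3.1]nonane | C(CC[C@H](c1ccc(OC)c(CC=C(C)C)c1OCOC)CO/C(Cl)=C\Cl)B1C2CCCC1CCC2 | intermediate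
22 | (4R)-5-{[(E)-1,2-dichloroethenyl]oxy}-4-Ar-pentan-1-ol | OCCC[C@H](c1ccc(OC)c(CC=C(C)C)c1OCOC)CO/C(Cl)=C\Cl | intermediate
23 | (4R)-5-{[(E)-1,2-dichloroethenyl]oxy}-4-Ar-pentanal | O=CCC[C@H](c1ccc(OC)c(CC=C(C)C)c1OCOC)CO/C(Cl)=C\Cl | intermediate
24 | (4R)-5-{[(E)-1,2-dichloroethenyl]oxy}-4-Ar-pentanoic acid | OC(=O)CC[C@H](c1ccc(OC)c(CC=C(C)C)c1OCOC)CO/C(Cl)=C\Cl | intermediate
25 | 1-acylimidazole of 24 | O=C(CC[C@H](c1ccc(OC)c(CC=C(C)C)c1OCOC)CO/C(Cl)=C\Cl)n1ccnc1 | intermediate
26 | (4R)-5-{[(E)-1,2-dichloroethenyl]oxy}-N-methoxy-N-methyl-4-Ar-pentanamide | CON(C)C(=O)CC[C@H](c1ccc(OC)c(CC=C(C)C)c1OCOC)CO/C(Cl)=C\Cl | intermediate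
27 | methyl vinyl ether | COC=C | starting material
28 | lithium (6R)-7-{[(E)-1,2-dichloroethenyl]oxy}-2-methoxy-3-[methoxy(methyl)amino]-6-Ar-hept-1-en-3-olate (C3 epimers) | C=C(OC)C([O-])(N(C)OC)CC[C@H](c1ccc(OC)c(CC=C(C)C)c1OCOC)CO/C(Cl)=C\Cl.[Li+] | intermediate
29 | lithium (6R)-7-[(lithioethynyl)oxy]-2-methoxy-3-[methoxy(methyl)amino]-6-Ar-hept-1-en-3-olate (C3 epimers) | C=C(OC)C([O-])(N(C)OC)CC[C@H](c1ccc(OC)c(CC=C(C)C)c1OCOC)COC#C[Li].[Li+] | intermediate
30 | (6R)-7-(ethynyloxy)-2-methoxy-6-Ar-hept-1-en-3-one | C=C(OC)C(=O)CC[C@H](c1ccc(OC)c(CC=C(C)C)c1OCOC)COC#C | intermediate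
31 | lithium (6R)-7-(ethynyloxy)-2-methoxy-6-Ar-hepta-1,3-dien-3-olate | C=C(OC)C([O-])=CC[C@H](c1ccc(OC)c(CC=C(C)C)c1OCOC)COC#C.[Li+] | intermediate
32 | (6R)-7-(ethynyloxy)-2-methoxy-6-Ar-4-(trifluoroacetyl)hept-1-en-3-one (C4 epimers, enolised) | C=C(OC)C(=O)C(C(=O)C(F)(F)F)C[C@H](c1ccc(OC)c(CC=C(C)C)c1OCOC)COC#C | intermediate
33 | (6R)-4-diazo-7-(ethynyloxy)-2-methoxy-6-Ar-hept-1-en-3-one | C=C(OC)C(=O)C(=[N+]=[N-])C[C@H](c1ccc(OC)c(CC=C(C)C)c1OCOC)COC#C | intermediate
34 | (4R)-5-(ethynyloxy)-2-(1-methoxyethenyl)-4-Ar-pent-1-en-1-one (vinylketene) | C=C(OC)C(=C=O)C[C@H](c1ccc(OC)c(CC=C(C)C)c1OCOC)COC#C | intermediate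
35 | (4R)-6-(1-methoxyethenyl)-4-Ar-2-oxabicyclo[4.2.0]oct-1(8)-en-7-one (C6 epimers) | O=C1C=C2OC[C@@H](c3ccc(OC)c(CC=C(C)C)c3OCOC)CC12C(=C)OC | intermediate
36 | 2-[(5R)-3-(1-methoxyethenyl)-5-Ar-5,6-dihydro-4H-pyran-2-yl]ethen-1-one (dienylketene) | O=C=CC1=C(C(=C)OC)C[C@H](c2ccc(OC)c(CC=C(C)C)c2OCOC)CO1 | intermediate
37 | (3R)-5-methoxy-3-Ar-3,4-dihydro-2H-1-benzopyran-7(6H)-one | O=C1C=C2OC[C@@H](c3ccc(OC)c(CC=C(C)C)c3OCOC)CC2=C(OC)C1 | intermediate
38 | (3R)-5-methoxy-3-[4-methoxy-2-(methoxymethoxy)-3-(3-methylbut-2-en-1-yl)phenyl]-3,4-dihydro-2H-1-benzopyran-7-ol | COc1cc(O)cc2c1C[C@H](c1ccc(OC)c(CC=C(C)C)c1OCOC)CO2 | intermediate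
39 | (3R)-3-[2-hydroxy-4-methoxy-3-(3-methylbut-2-en-1-yl)phenyl]-5-methoxy-3,4-dihydro-2H-1-benzopyran-7-ol | COc1cc(O)cc2c1C[C@H](c1ccc(OC)c(CC=C(C)C)c1O)CO2 | target

Total step count: 15. Longest linear sequence: 15 steps (1 → 39).

Steps most likely to fail

1. Step 14 (proposed new method).
- What may go wrong: the carbene or ketene may be diverted before the intramolecular cycloaddition. Possible diversions are a 1,2-hydrogen shift from C4 to the carbene, capture of the ketene by the prenyl alkene, by the product phenol or by a second ketene, or thermal retro-ene loss of the ynol ether.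
- Fallback (known chemistry): the pyran ring is closed by etherification onto a preformed A ring; it sets out from imide 13 and comes back at 38. Commercial 2,4-dihydroxy-6-methoxybenzaldehyde would be bis-allylated (allyl bromide, K2CO3, DMF) to 2,4-bis(allyloxy)-6-methoxybenzaldehyde F1. Reduction (NaBH4, MeOH) would give [2,4-bis(allyloxy)-6-methoxyphenyl]methanol F2, and PBr3 (Et2O, −20 °C, used at once) would give 2,4-bis(allyloxy)-6-methoxybenzyl bromide F3. Evans alkylation of the sodium enolate of 13 with F3, under the same facial control as in step 6, should give the (2R)-benzylated imide F4. LiBH4 would then give the (2R)-propanol F5, and Pd(PPh3)4/morpholine would remove both allyl ethers to give the resorcinol alcohol F6. Intramolecular Mitsunobu etherification (PPh3, DIAD, THF, high dilution) through the ortho phenol closes the pyran ring and delivers 38, which continues through step 15.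

2. Step 13.
- What may go wrong: the sulfonyl azide may add to the electron-rich alkyne, the terminal alkyne C–H may be deprotonated during enolate formation, or the ynol ether may hydrate during work-up.
- Fallback: the alkyne terminus is capped; it sets out from Weinreb amide 26 and comes back at 33. Step 12 would be run as written, but the lithium alkynyl ether is quenched with Me3SiCl instead of a proton source. Aqueous work-up then gives the C-silylated ketone (6R)-2-methoxy-6-Ar-7-{[(trimethylsilyl)ethynyl]oxy}hept-1-en-3-one F7. The same diazo transfer on this capped, non-acidic alkyne should give the silylated diazo ketone F8, and TBAF (THF, −20 °C) then removes the silyl group to give 33.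

3. Step 12.
- What may go wrong: the tetrahedral adduct may collapse early, so that organolithium over-adds to the liberated ketone, or the chlorine–lithium exchange may be incomplete.
- Fallback: C7 is carried at the alcohol oxidation level through the unmasking; it sets out from alcohol 22 and comes back at 30. Compound 22 would be oxidised only as far as aldehyde 23 (Dess–Martin periodinane, NaHCO3, CH2Cl2). Addition of 1-methoxyvinyllithium, followed without work-up by n-BuLi (−78 → −40 °C) while the carbinol oxygen is held as its lithium salt and cannot revert to a carbonyl, should give (6R)-7-(ethynyloxy)-2-methoxy-6-Ar-hept-1-en-3-ol F9 as inconsequential carbinol epimers. Non-acidic oxidation (MnO2, CH2Cl2, or SO3·pyridine/DMSO/i-Pr2NEt) then gives 30.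

Further compounds
F1 | step 14 | 2,4-bis(prop-2-en-1-yloxy)-6-methoxybenzaldehyde | COc1cc(OCC=C)cc(OCC=C)c1C=O
F2 | step 14 | [2,4-bis(prop-2-en-1-yloxy)-6-methoxyphenyl]methanol | COc1cc(OCC=C)cc(OCC=C)c1CO
F3 | step 14 | 2-(bromomethyl)-1-methoxy-3,5-bis(prop-2-en-1-yloxy)benzene | COc1cc(OCC=C)cc(OCC=C)c1CBr
F4 | step 14 | (4R)-4-benzyl-3-{(2R)-3-[2,4-bis(prop-2-en-1-yloxy)-6-methoxyphenyl]-2-Ar-propanoyl}-1,3-oxazolidin-2-one | COc1cc(OCC=C)cc(OCC=C)c1C[C@H](c1ccc(OC)c(CC=C(C)C)c1OCOC)C(=O)N1[C@H](Cc2ccccc2)COC1=O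
F5 | step 14 | (2R)-3-[2,4-bis(prop-2-en-1-yloxy)-6-methoxyphenyl]-2-Ar-propan-1-ol | COc1cc(OCC=C)cc(OCC=C)c1C[C@H](c1ccc(OC)c(CC=C(C)C)c1OCOC)CO
F6 | step 14 | 4-[(2R)-3-hydroxy-2-Ar-propyl]-5-methoxybenzene-1,3-diol | COc1cc(O)cc(O)c1C[C@H](c1ccc(OC)c(CC=C(C)C)c1OCOC)CO
F7 | step 13 | (6R)-2-methoxy-6-Ar-7-{[(trimethylsilyl)ethynyl]oxy}hept-1-en-3-one | C=C(OC)C(=O)CC[C@H](c1ccc(OC)c(CC=C(C)C)c1OCOC)COC#C[Si](C)(C)C
F8 | step 13 | (6R)-4-diazo-2-methoxy-6-Ar-7-{[(trimethylsilyl)ethynyl]oxy}hept-1-en-3-one | C=C(OC)C(=O)C(=[N+]=[N-])C[C@H](c1ccc(OC)c(CC=C(C)C)c1OCOC)COC#C[Si](C)(C)C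
F9 | step 12 | (6R)-7-(ethynyloxy)-2-methoxy-6-Ar-hept-1-en-3-ol (C3 epimers) | C=C(OC)C(O)CC[C@H](c1ccc(OC)c(CC=C(C)C)c1OCOC)COC#C
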